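The numbers in the tables come from a simulation on assumed constants; the scatter is artificial.

Should the next run keep the second substrate at 0.170 M, or does that charge cost too much of the rate of making target?

* apparent order in second substrate when 20 % of the starting material are converted (percent change of the rate of making target for one percent more second substrate charged)
* apparent order in free catalyst when 20 % of the starting material are converted (percent change of the rate of making target for one percent more free catalyst charged)

| flask | starting material | second substrate | free catalyst | added ligand | remark |
|---|---|---|---|---|---|
| Saturday's | 0.17 M | 0.17 M | 12 mM | 35 mM | the very flask that is asked about, followed so far |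
| Thursday's | 0.17 M | 0.34 M | 12 mM | 35 mM | run made earlier |
| flask | 0.17 M | 0.170 M | 12 mM | 35 mM |  |

- Saturday's (time / s: target / %, starting material / %): 10.0: 14.3, 83.7; 12.0: 14.3, 83.7; 20.0: 23.6, 77.3; 30.0: 33.0, 68.5; 50.0: 47.3, 53.3; 80.0: 61.6, 36.3; 120: 77.2, 21.4
- Thursday's (time / min: target / %, starting material / %): 0.200: 14.1, 83.9; 0.333: 19.0, 80.3; 0.417: 25.7, 75.3; 0.667: 33.6, 64.6; 1.00: 42.7, 57.0; 1.50: 56.5, 42.3; 2.50: 76.2, 24.8

(each reading ± 1 percentage point)

- the earlier runs were read with a standard deviation of 1 percentage point
- steps thought possible: starting material + free catalyst <-> catalyst intermediate A; catalyst intermediate A -> free catalyst + target; second substrate + free catalyst <-> catalyst intermediate B; catalyst intermediate B -> free catalyst + second product; free catalyst + added ligand <-> idle complex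
- no earlier run changes the charge of free catalyst; that part of a forecast is a guess
- what is bound to the catalyst counts as converted

Saturday's and Thursday's runs differ in the charge of second substrate, so I compare them. From the charge to the last reading, I take an apparent first-order constant from the target: 0.0123 s⁻¹ on Saturday's reading and 0.00957 s⁻¹ on Thursday's. Suppose the rate goes as 1/(1+x), with x proportional to c(second substrate). Doubling the charge then gives a ratio of constants from which x follows, and the share x/(1+x) comes out as the Saturday constant over the Thursday constant, minus one. I call this the held share, the part of the catalyst that second substrate keeps from making target on Saturday's charge, and read 28.7 %. The apparent order in second substrate is minus this share, so my own reckoning for Saturday's recipe gives −0.287. That reading carries the scatter of two single points. On this reckoning, one percent more second substrate costs that fraction of one percent of the rate of making target, so I keep the charge. No run changes the free catalyst, so I reckon no catalyst order of my own.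

The forecast gives −0.38 in second substrate and 1.2 in free catalyst, on the ground that “Doubling the second substrate therefore cuts the rate to about 0.73”. Its order in second substrate differs from mine; it calls its catalyst order an extrapolation.

The flask gives −0.31 in second substrate and 1.2 in free catalyst, so the forecast's order in second substrate is too low and its order in free catalyst is within the tolerance.

starting material + free catalyst ⇌ catalyst intermediate A (K = 11.0 L mol⁻¹, k = 2.60 L mol⁻¹ s⁻¹); catalyst intermediate A → free catalyst + target (k = 0.770 s⁻¹); second substrate + free catalyst ⇌ catalyst intermediate B (K = 8.50 L mol⁻¹, k = 0.280 L mol⁻¹ s⁻¹); catalyst intermediate B → free catalyst + second product (k = 0.0390 s⁻¹); free catalyst + added ligand ⇌ idle complex (K = 20.0 L mol⁻¹, k = 0.0820 L mol⁻¹ s⁻¹) With the step from second substrate and free catalyst to catalyst intermediate B taken away, both ways, the order in second substrate goes from −0.31 to 0, the largest single effect on it. The held share of 28.7 %, read off Saturday's and Thursday's runs, gives −0.287 as an order, against the flask's −0.31.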